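## Retrosynthetic overview
1. The target comes from global debenzylation of the tri-O-benzyl diol **14**, which comes from reduction of the C9'' aldehyde of **13**.
2. **13** (C7''/C8'' syn, i.e. threo) comes from one catalytic asymmetric Mukaiyama-type aldol. The nucleophile is the (Z)-enol silane **11** of a flavone-bearing aryloxyacetaldehyde, and the electrophile is 4-benzyloxybenzaldehyde (**12**). This sets both side-chain stereocenters and uses the achiral aldehyde **9** as the only carbon source for C8''/C9''.
3. The diaryl ether is made early by Williamson alkylation at a primary carbon, because SN2 at the hindered secondary C8'' with a 2,6-dimethoxyphenoxide would fail.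
4. Ring order: phloroglucinol ring A and syringyl ring B are the starting arenes. Pyranone ring C is closed by Claisen–Schmidt condensation then I2/DMSO cyclization. No other rings are formed.

Assumptions (one line each):
- The 5-OH and 7-OH are carried as benzyl ethers and the side-chain phenol as a benzyl ether.
- Configuration (7''S,8''S) is syn (threo) in the zigzag drawing.
- The IDPi antipode that gives 7''S,8''S is found by screening both enantiomers.

## Route

**Step 1**
Reactants: **1** 2,4,6-trihydroxyacetophenone; **2** benzyl bromide
Product: **3** 2'-hydroxy-4',6'-bis(benzyloxy)acetophenone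
Conditions: BnBr (2.1 equiv), K2CO3, acetone, reflux
Reagents that add atoms: benzyl bromide, BrCc1ccccc1
Why: Williamson O-benzylation. The chelated 2'-OH stays free, so the 4'- and 6'-OH groups are alkylated.

**Step 2**
Reactants: **4** syringaldehyde; **5** 2-bromoethanol
Product: **6** 4-(2-hydroxyethoxy)-3,5-dimethoxybenzaldehyde
Conditions: **5** (1.5 equiv), K2CO3, cat. KI, DMF, 80 °C
Reagents that add atoms: 2-bromoethanol, OCCBr
Why: Williamson etherification of the phenoxide at a primary carbon. The hydroxyethyl group is a robust masked aldehyde that survives base and I2/DMSO and is unmasked by oxidation in step 5.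

**Step 3**
Reactants: **3**; **6**
Product: **7** (E)-chalcone, 1-[2-hydroxy-4,6-bis(benzyloxy)phenyl]-3-[4-(2-hydroxyethoxy)-3,5-dimethoxyphenyl]prop-2-en-1-one
Conditions: KOH (aq.), EtOH, rt, 48 h
Reagents that add atoms: none
Why: Claisen–Schmidt aldol condensation. The benzyl ethers and the primary alcohol are base-stable.

**Step 4**
Reactants: **7**
Product: **8** 5,7-bis(benzyloxy)-2-[4-(2-hydroxyethoxy)-3,5-dimethoxyphenyl]-4H-chromen-4-one
Conditions: I2 (0.2 equiv), DMSO, 120 °C, 3 h
Reagents that add atoms: none
Why: Oxidative cyclization of a 2'-hydroxychalcone (I2/DMSO: oxa-Michael closure to the flavanone, then iodination and elimination) closes ring C and gives the flavone.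

**Step 5**
Reactants: **8**
Product: **9** 2-{4-[5,7-bis(benzyloxy)-4-oxo-4H-chromen-2-yl]-2,6-dimethoxyphenoxy}acetaldehyde
Conditions: Dess–Martin periodinane, NaHCO3, CH2Cl2, 0 °C to rt
Reagents that add atoms: none
Why: Dess–Martin oxidation of the primary alcohol. The benzyl ethers and the flavone are inert, and buffering avoids acid-driven enolization of the product.

**Step 6**
Reactants: **9**; **10** trimethylsilyl triflate
Product: **11** (Z)-TMS enol ether of **9**, ArO–CH=CH–OSiMe3 with the two oxygens cis
Conditions: TMSOTf (1.3 equiv), Et3N (2 equiv), CH2Cl2, 0 °C, 1 h. Evaporate, take up in dry toluene, filter off ammonium salts under N2, use crude.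
Reagents that add atoms: TMSOTf, C[Si](C)(C)OS(=O)(=O)C(F)(F)F
Why: Soft enolization and O-silylation. The cis-effect of a 1,2-dioxygenated alkene strongly favours the Z-enol ether, which is what sets the syn relationship in step 7.

**Step 7**
Reactants: **11**; **12** 4-(benzyloxy)benzaldehyde (3 equiv)
Product: **13** (2R,3S)-3-[4-(benzyloxy)phenyl]-3-(trimethylsilyloxy)-2-aryloxypropanal, with aryl = 4-[5,7-bis(benzyloxy)-4-oxochromen-2-yl]-2,6-dimethoxyphenyl. This is C8''(S), C7''(S) in the target numbering; the C8'' descriptor is R here only because CHO outranks C7 in CIP priority.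
Conditions: chiral BINOL-derived IDPi catalyst (imidodiphosphorimidate, 5 mol%), toluene/CH2Cl2 4:1, –60 °C, 48 h, slow addition of **11**
Reagents that add atoms: none beyond the reactants (the TMS group ends up on the C7'' oxygen of **13**)
Why: Proposed new method: the silylated chiral IDPi acts as a confined silylium-type Lewis acid that activates **12**, so its aldehyde enantioface sets C7''. The Z-configured α-aryloxy enol silane adds through a synclinal open transition state, so C8'' is set syn (threo) relative to C7''. Closest known reaction type: IDPi-catalysed Mukaiyama aldol of silyl ketene acetals and enol ethers with aromatic aldehydes. Syn selectivity from Z-glycolate-type enolates is also known. This route does not use an aryloxy aldehyde-derived flavone enol silane to build a β-O-4 glycerol ether.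

**Step 8**
Reactants: **13**
Product: **14** (2S,3S)-3-[4-(benzyloxy)phenyl]-2-{4-[5,7-bis(benzyloxy)-4-oxochromen-2-yl]-2,6-dimethoxyphenoxy}propane-1,3-diol
Conditions: NaBH4 (1.5 equiv), THF/MeOH 1:1, 0 °C, 15 min; aqueous NH4Cl quench
Reagents that add atoms: none
Why: Chemoselective hydride reduction of the aldehyde. Methanolysis removes the TMS ether, and the short, cold reaction avoids retro-aldol and flavone reduction. No stereocenter is touched.

**Step 9**
Reactants: **14**
Product: **15** target, (–)-(7''S,8''S)-4'',5,7-trihydroxy-3',5'-dimethoxy-4',8''-oxyflavonolignan-7'',9''-diol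
Conditions: H2 (1 atm), 10% Pd/C, THF/MeOH 1:1, rt, 2–3 h (monitor closely)
Reagents that add atoms: none (hydrogen only)
Why: Hydrogenolysis of the three aryl benzyl ethers. Benzyl cleavage is faster than benzylic C–O cleavage or C2=C3 reduction, and the stereocenters are not involved.

## Compound list
1 | 2,4,6-trihydroxyacetophenone | CC(=O)c1c(O)cc(O)cc1O | starting material
2 | benzyl bromide | BrCc1ccccc1 | starting material
3 | 2'-hydroxy-4',6'-bis(benzyloxy)acetophenone | CC(=O)c1c(O)cc(OCc2ccccc2)cc1OCc1ccccc1 | intermediate
4 | syringaldehyde | COc1cc(C=O)cc(OC)c1O | starting material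
5 | 2-bromoethanol | OCCBr | starting material
6 | 4-(2-hydroxyethoxy)-3,5-dimethoxybenzaldehyde | COc1cc(C=O)cc(OC)c1OCCO | intermediate
7 | (E)-chalcone | COc1cc(/C=C/C(=O)c2c(O)cc(OCc3ccccc3)cc2OCc2ccccc2)cc(OC)c1OCCO | intermediate
8 | 5,7-bis(benzyloxy)-2-[4-(2-hydroxyethoxy)-3,5-dimethoxyphenyl]chromen-4-one | COc1cc(cc(OC)c1OCCO)-c1cc(=O)c2c(OCc3ccccc3)cc(OCc3ccccc3)cc2o1 | intermediate
9 | flavone aryloxyacetaldehyde | COc1cc(cc(OC)c1OCC=O)-c1cc(=O)c2c(OCc3ccccc3)cc(OCc3ccccc3)cc2o1 | intermediate
10 | trimethylsilyl triflate | C[Si](C)(C)OS(=O)(=O)C(F)(F)F | starting material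
11 | (Z)-TMS enol ether of 9 | COc1cc(cc(OC)c1O/C=C\O[Si](C)(C)C)-c1cc(=O)c2c(OCc3ccccc3)cc(OCc3ccccc3)cc2o1 | intermediate
12 | 4-(benzyloxy)benzaldehyde | O=Cc1ccc(OCc2ccccc2)cc1 | starting material
13 | syn aldol aldehyde, 7''-OTMS | COc1cc(cc(OC)c1O[C@@H](C=O)[C@@H](O[Si](C)(C)C)c1ccc(OCc2ccccc2)cc1)-c1cc(=O)c2c(OCc3ccccc3)cc(OCc3ccccc3)cc2o1 | intermediate
14 | tri-O-benzyl diol | COc1cc(cc(OC)c1O[C@@H](CO)[C@@H](O)c1ccc(OCc2ccccc2)cc1)-c1cc(=O)c2c(OCc3ccccc3)cc(OCc3ccccc3)cc2o1 | intermediate
15 | target (7''S,8''S) | COc1cc(-c2cc(=O)c3c(O)cc(O)cc3o2)cc(OC)c1O[C@@H](CO)[C@@H](O)c1ccc(O)cc1 | target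

## Totals
- Total steps: 9.
- Longest linear sequence: 8 (1→3→7→8→9→11→13→14→15, or equivalently from **4** via **6**).

## Three steps most likely to fail
1. **Step 7, the proposed new aldol.**
   - Risks: low syn:anti ratio, background protodesilylation giving achiral aldol or self-aldol of the donor, and catalyst quenching by residual Et3N.
   - Fallback (known chemistry, different approach): oxidize **8** to the aryloxyacetic acid and couple it to an Evans 4-benzyloxazolidinone (auxiliary enantiomer chosen for 7''S,8''S). Then do an Evans boron-enolate syn-aldol with **12** (Bu2BOTf, Et3N), and remove the auxiliary by LiBH4 reduction to give **14** directly.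
2. **Step 9, global hydrogenolysis.**
   - Risks: benzylic C7''–O cleavage of the p-hydroxybenzylic alcohol, or saturation of the flavone C2=C3.
   - Fallback: swap to Lewis-acid debenzylation of **14** with BCl3 and pentamethylbenzene (cation scavenger) at –78 °C, which avoids hydrogenation chemistry entirely.
3. **Step 4, I2/DMSO cyclization with a free primary alcohol.**
   - Risk: over-oxidation or iodination.
   - Fallback: stepwise ring closure. Cyclize chalcone **7** to the flavanone (NaOAc, EtOH, reflux), then dehydrogenate with DDQ in dioxane.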